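**Retrosynthetic overview**
- The C11–C12 bond is made last, by hydroboration of a C9 exocyclic methylene (sets C9) and B-alkyl Suzuki–Miyaura coupling with an (E)-dienyl iodide; the O6 angelate and the 7β-OH come from a 6α,8α-dihydroxy-7-ketone.
- The 8α-OH and the C9=C11 methylene come from deconjugative α-hydroxylation of a Δ8-en-7-one dienolate; 5α-H and 6α-OH come from dissolving-metal reduction and Rubottom oxidation of a cross-conjugated bicyclic dienone.
- Ring A (formed second) is closed at C4–C5 by a cobalt-hydride cycloisomerisation of a 4,4-disubstituted cyclohexadienone (the new step).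
- Ring B (formed first) comes from aldol condensation of a 1,5-diketone released from a doubly alkylated valinol bicyclic lactam, which sets the C10 quaternary centre.
- Four fragments converge: the δ-keto acid/lactam core, 5-iodo-2-methylpent-1-ene, angelic mixed anhydride and (E)-1-iodo-2-methylbuta-1,3-diene.

Convention: bicyclic compounds carry labdane numbering (ring A = C1–C5 plus C10, ring B = C5–C10, C11 on C9, C17 on C8, C20 on C10); α and β mean below and above the ring plane when the C10 methyl is drawn up (β).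

Assumption: the second alkylation of the valinol-derived bicyclic lactam takes place on the endo face (anti to the angular ethyl group), the usual selectivity of this auxiliary; the configuration at C10 is drawn on that basis.

**Fragment A: ring A chain**

Step 1
Reactants: 1 5-chloropentan-2-one
Product: 2 5-chloro-2-methylpent-1-ene
Conditions: Ph3PCH3Br, KOtBu, THF, 0 °C; then 1, 0 °C → rt
Reagents that add atoms: methyltriphenylphosphonium bromide, C[P+](c1ccccc1)(c1ccccc1)c1ccccc1.[Br-]
Why: Wittig methylenation of the methyl ketone with preformed ylide at low temperature outruns enolisation and gives the 1,1-disubstituted alkene that later serves as the radical precursor.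

Step 2
Reactants: 2 5-chloro-2-methylpent-1-ene
Product: 3 5-iodo-2-methylpent-1-ene
Conditions: NaI, acetone, reflux, dark
Reagents that add atoms: sodium iodide, [Na+].[I-]
Why: Finkelstein exchange, driven by precipitation of NaCl, gives the primary iodide needed for enolate alkylation.

**Core**

Step 3
Reactants: 4 glutaric anhydride
Product: 5 5-oxoheptanoic acid
Conditions: EtMgBr (1.05 equiv), THF, −78 → −20 °C; 1 M HCl
Reagents that add atoms: ethylmagnesium bromide, CC[Mg]Br
Why: Grignard mono-addition to a cyclic anhydride at low temperature stops at the keto carboxylate, because the magnesium carboxylate deactivates the product toward a second addition.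

Step 4
Reactants: 5 5-oxoheptanoic acid; 6 (S)-valinol
Product: 7 (3S,8aR)-8a-ethyl-3-(propan-2-yl)hexahydro-5H-[1,3]oxazolo[3,2-a]pyridin-5-one
Conditions: TsOH·H2O (cat.), PhMe, reflux, Dean–Stark
Reagents that add atoms: none
Why: Meyers bicyclic lactam formation by cyclodehydration gives the thermodynamic N,O-ketal with the angular ethyl cis to the isopropyl group, so the valinol centre fixes C8a.

Step 5
Reactants: 7 bicyclic lactam
Product: 9 (3S,8aR)-8a-ethyl-6-methyl-3-(propan-2-yl)hexahydro-5H-[1,3]oxazolo[3,2-a]pyridin-5-one (C6 epimers), via lithium enolate 8 (not isolated)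
Conditions: LiN(iPr)2, THF, −78 °C; MeI, −78 → 0 °C
Reagents that add atoms: iodomethane, IC
Why: Lactam enolate methylation (Meyers alkylation) needs no selectivity here because this centre is re-enolised in the next step.

Step 6
Reactants: 9 6-methyl lactam; 3 5-iodo-2-methylpent-1-ene
Product: 11 (3S,6S,8aR)-8a-ethyl-6-methyl-6-(4-methylpent-4-en-1-yl)-3-(propan-2-yl)hexahydro-5H-[1,3]oxazolo[3,2-a]pyridin-5-one, via lithium enolate 10 (not isolated)
Conditions: LiN(iPr)2, THF, −78 °C; 3, DMPU, −78 → −20 °C; chromatography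
Reagents that add atoms: none
Why: In the second Meyers alkylation the trisubstituted lactam enolate takes the iodide on the endo face, anti to the angular ethyl group, which sets the quaternary centre (future C10) with the methyl exo, and the minor epimer is removed by chromatography.

Step 7
Reactants: 11 dialkylated lactam
Product: 14 (4S)-2,3,4-trimethyl-4-(4-methylpent-4-en-1-yl)cyclohex-2-en-1-one, via keto oxazolidine 12 (not isolated), via 1,5-diketone 13 (not isolated)
Conditions: MeLi, THF, −78 → 0 °C; aq. Bu4N·H2PO4 (1 M), EtOH, reflux; pyrrolidine, AcOH, PhMe, reflux (Dean–Stark)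
Reagents that add atoms: methyllithium, [Li]C; water, O
Why: MeLi adds once to the non-enolisable lactam carbonyl, buffered hydrolysis frees the 1,5-diketone and the auxiliary, and enamine-mediated aldol condensation, in which only the unhindered ethyl ketone can form the enamine, closes ring B as the tetrasubstituted enone without touching the quaternary centre.

Step 8
Reactants: 14 cyclohexenone
Product: 15 (4S)-2,3,4-trimethyl-4-(4-methylpent-4-en-1-yl)cyclohexa-2,5-dien-1-one
Conditions: IBX (2.5 equiv), DMSO/PhF (1:2), 75 °C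
Reagents that add atoms: none
Why: IBX dehydrogenation of the enone at its only enolisable α′,β′ positions gives the cross-conjugated dienone and leaves the isolated alkene alone.

Step 9
Reactants: 15 monocyclic dienone
Product: 16 (4aR)-3,4,4a,8,8-pentamethyl-5,6,7,8-tetrahydronaphthalen-2(4aH)-one
Conditions: (salen)CoCl (5 mol %, trivalent cobalt; salen = N,N′-bis(3,5-di-tert-butylsalicylidene)cyclohexane-1,2-diaminate), PhSiH3 (10 mol %), degassed PhH, 25–40 °C
Reagents that add atoms: none
Why: Proposed new method: a cobalt hydride formed from (salen)CoCl and catalytic PhSiH3 transfers a hydrogen atom (MHAT) to the electron-rich 1,1-disubstituted alkene to give the tertiary C4 radical, which adds 6-exo to the only unsubstituted β-carbon of the dienone (C5, since C9 is blocked by its methyl), and the resulting α-keto radical returns its now weak C5–H to divalent cobalt, which regenerates the enone and the hydride in a redox-neutral cycloisomerisation that closes ring A, builds the C4 quaternary centre and leaves C5 trigonal so that no cis ring fusion is fixed; the closest known reactions are cobalt-salen MHAT alkene isomerisation and diene cycloisomerisation and the iron-mediated reductive (Giese-type) alkene–enone coupling.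

Step 10
Reactants: 16 bicyclic dienone
Product: 20 (1R,4aS,8aS)-1-hydroxy-3,4,4a,8,8-pentamethyl-4a,5,6,7,8,8a-hexahydronaphthalen-2(1H)-one, via lithium dienolate 17 (not isolated), via trimethylsilyl dienol ether 18 (not isolated), via 6α-silyloxy ketone 19 (not isolated)
Conditions: Li (2.2 equiv), t-BuOH (1.0 equiv), NH3(l)/THF, −78 °C; isoprene; Me3SiCl, Et3N, THF, −78 → 0 °C; mCPBA, NaHCO3, CH2Cl2, −20 °C; aq. citric acid, MeOH
Reagents that add atoms: meta-chloroperbenzoic acid, O=C(OO)c1cccc(Cl)c1
Why: Dissolving-metal reduction takes the less substituted enone arm with axial protonation at C5 (trans-decalin, 5α-H), and Rubottom oxidation of the resulting regiodefined silyl dienol ether occurs on the α face because the β face is blocked by the axial C10 and C4 methyls, which gives the 6α-alcohol.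

Step 11
Reactants: 20 6α-hydroxy enone
Product: 22 6α,8α-dihydroxy-4,4,8β,10β-tetramethyl-9-methylene-5α-decalin-7-one, via dilithium alkoxide dienolate 21 (not isolated)
Conditions: LiN(iPr)2 (3.2 equiv), THF, −78 → −40 °C; 2-(phenylsulfonyl)-3-phenyloxaziridine, −78 °C; aq. NH4Cl
Reagents that add atoms: 2-(phenylsulfonyl)-3-phenyloxaziridine, O=S(=O)(c1ccccc1)N1OC1c1ccccc1
Why: The C6 alkoxide suppresses α′-deprotonation, so the base removes a γ-proton from the C9 methyl, and Davis oxidation of the extended dienolate at its α-carbon (C8) from the α face, anti to the axial C10 methyl, installs the 8α-hydroxyl and the C9=C11 methylene in one deconjugative α-hydroxylation.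

**Fragment C: angelate donor**

Step 12
Reactants: 23 angelic acid
Product: 24 angelic 2,4,6-trichlorobenzoic anhydride
Conditions: 2,4,6-trichlorobenzoyl chloride, Et3N, PhMe, 0 °C → rt; filter, concentrate
Reagents that add atoms: 2,4,6-trichlorobenzoyl chloride, O=C(Cl)c1c(Cl)cc(Cl)cc1Cl
Why: Mixed-anhydride formation with the Yamaguchi reagent activates the acid under conditions that do not isomerise the Z alkene to the tiglate.

Step 13
Reactants: 22 dihydroxy ketone; 24 angelic mixed anhydride
Product: 25 6α-angeloyloxy-8α-hydroxy-4,4,8β,10β-tetramethyl-9-methylene-5α-decalin-7-one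
Conditions: PhMe, 80 °C, 24 h (no DMAP)
Reagents that add atoms: none
Why: In this Yamaguchi-type acylation without nucleophilic catalyst the secondary 6α-alcohol attacks the unhindered angeloyl carbonyl, the tertiary 8-alcohol is inert, and the Z geometry is kept.

Step 14
Reactants: 25 angeloyloxy ketone
Product: 26 6α-angeloyloxy-4,4,8β,10β-tetramethyl-9-methylene-5α-decalin-7β,8α-diol
Conditions: NaBH4, CeCl3·7H2O, MeOH/THF, −40 °C
Reagents that add atoms: none
Why: Luche-type reduction delivers hydride axially from the α face, since the β face is shielded by the axial 8β and 10β methyls, which gives the equatorial 7β-alcohol while the conjugated ester survives at low temperature.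

**Fragment B: dienyl iodide**

Step 15
Reactants: 27 prop-2-yn-1-ol
Product: 29 (E)-3-iodo-2-methylprop-2-en-1-ol, via alkenylalane 28 (not isolated)
Conditions: Me3Al (3 equiv), Cp2ZrCl2 (0.25 equiv), CH2Cl2, 0 °C → rt; I2, THF, −30 → 0 °C
Reagents that add atoms: trimethylaluminium, C[Al](C)C; iodine, [I][I]
Why: Negishi zirconium-catalysed carboalumination adds methyl and aluminium syn across the alkyne with methyl on the internal carbon, and iodinolysis with retention gives the (E)-iodoalkene.

Step 16
Reactants: 29 (E)-3-iodo-2-methylprop-2-en-1-ol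
Product: 30 (E)-3-iodo-2-methylprop-2-enal
Conditions: MnO2, CH2Cl2, rt
Reagents that add atoms: none
Why: MnO2 oxidises the allylic alcohol to the enal under neutral conditions without scrambling the alkene geometry.

Step 17
Reactants: 30 (E)-3-iodo-2-methylprop-2-enal
Product: 31 (E)-1-iodo-2-methylbuta-1,3-diene
Conditions: Ph3PCH3Br, KOtBu, Et2O, 0 °C; then 30, −78 → 0 °C; kept as a cold Et2O solution in the dark
Reagents that add atoms: methyltriphenylphosphonium bromide, C[P+](c1ccccc1)(c1ccccc1)c1ccccc1.[Br-]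
Why: Wittig methylenation of the aldehyde builds the terminal vinyl group and leaves the iodoalkene geometry untouched.

**Fragment union**

Step 18
Reactants: 26 methylene diol monoangelate; 31 (E)-1-iodo-2-methylbuta-1,3-diene
Product: 33 (12E)-6α-angeloyloxylabda-12,14-diene-7β,8α-diol (CNP0189082.1), via B-alkyl-9-BBN adduct 32 (not isolated)
Conditions: 9-BBN (4 equiv), THF, 0 → 50 °C; then 31, Pd(dppf)Cl2 (10 mol %), AsPh3, aq. K3PO4 (3 M), DMF, rt, dark
Reagents that add atoms: none
Why: 9-BBN adds to the exocyclic methylene from the α face, the β face being blocked by the two axial methyls, which puts hydrogen on C9α and boron on C11, and B-alkyl Suzuki–Miyaura coupling with the (E)-dienyl iodide then forms C11–C12 with retention of alkene geometry.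

**Compound list**

1 | 5-chloropentan-2-one | CC(=O)CCCCl | starting material
2 | 5-chloro-2-methylpent-1-ene | C=C(C)CCCCl | intermediate
3 | 5-iodo-2-methylpent-1-ene | ICCCC(C)=C | intermediate
4 | glutaric anhydride (oxane-2,6-dione) | O=C1CCCC(=O)O1 | starting material
5 | 5-oxoheptanoic acid | CCC(=O)CCCC(=O)O | intermediate
6 | (S)-valinol, (2S)-2-amino-3-methylbutan-1-ol | CC(C)[C@H](N)CO | starting material
7 | (3S,8aR)-8a-ethyl-3-(propan-2-yl)hexahydro-5H-[1,3]oxazolo[3,2-a]pyridin-5-one (ethyl cis to isopropyl) | CC[C@@]12CCCC(=O)N1[C@@H](C(C)C)CO2 | intermediate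
8 | lithium enolate of 7 (O–Li on C5, C5=C6) | CC[C@@]12CCC=C(O[Li])N1[C@@H](C(C)C)CO2 | intermediate
9 | (3S,8aR)-8a-ethyl-6-methyl-3-(propan-2-yl)hexahydro-5H-[1,3]oxazolo[3,2-a]pyridin-5-one, mixture of C6 epimers | CC[C@@]12CCC(C)C(=O)N1[C@@H](C(C)C)CO2 | intermediate
10 | lithium enolate of 9 (O–Li on C5, C5=C6) | CC[C@@]12CCC(C)=C(O[Li])N1[C@@H](C(C)C)CO2 | intermediate
11 | (3S,6S,8aR)-8a-ethyl-6-methyl-6-(4-methylpent-4-en-1-yl)-3-(propan-2-yl)hexahydro-5H-[1,3]oxazolo[3,2-a]pyridin-5-one | CC[C@@]12CC[C@](C)(CCCC(C)=C)C(=O)N1[C@@H](C(C)C)CO2 | intermediate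
12 | (3S)-5-[(2R,4S)-2-ethyl-4-(propan-2-yl)-1,3-oxazolidin-2-yl]-3-methyl-3-(4-methylpent-4-en-1-yl)pentan-2-one | CC[C@@]1(CC[C@](C)(CCCC(C)=C)C(C)=O)N[C@@H](C(C)C)CO1 | intermediate
13 | (3S)-3-methyl-3-(4-methylpent-4-en-1-yl)octane-2,6-dione | CCC(=O)CC[C@](C)(CCCC(C)=C)C(C)=O | intermediate
14 | (4S)-2,3,4-trimethyl-4-(4-methylpent-4-en-1-yl)cyclohex-2-en-1-one | CC1=C(C)[C@@](C)(CCCC(C)=C)CCC1=O | intermediate
15 | (4S)-2,3,4-trimethyl-4-(4-methylpent-4-en-1-yl)cyclohexa-2,5-dien-1-one | CC1=C(C)[C@@](C)(CCCC(C)=C)C=CC1=O | intermediate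
16 | (4aR)-3,4,4a,8,8-pentamethyl-5,6,7,8-tetrahydronaphthalen-2(4aH)-one (4,4,8,9,10β-pentamethyl-5,8-dien-7-one) | CC1=C(C)[C@@]2(C)CCCC(C)(C)C2=CC1=O | intermediate
17 | lithium 4,4,8,9,10β-pentamethyl-5α-H-hexalin-6,8-dien-7-olate | CC1=C(C)[C@@]2(C)CCCC(C)(C)[C@@H]2C=C1O[Li] | intermediate
18 | 7-(trimethylsilyloxy)-4,4,8,9,10β-pentamethyl-5α-H-hexalin-6,8-diene | CC1=C(C)[C@@]2(C)CCCC(C)(C)[C@@H]2C=C1O[Si](C)(C)C | intermediate
19 | 6α-(trimethylsilyloxy)-4,4,8,9,10β-pentamethyl-5α-H-octal-8-en-7-one | CC1=C(C)[C@@]2(C)CCCC(C)(C)[C@@H]2[C@@H](O[Si](C)(C)C)C1=O | intermediate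
20 | (1R,4aS,8aS)-1-hydroxy-3,4,4a,8,8-pentamethyl-4a,5,6,7,8,8a-hexahydronaphthalen-2(1H)-one (6α-hydroxy-4,4,8,9,10β-pentamethyl-5α-H-octal-8-en-7-one) | CC1=C(C)[C@@]2(C)CCCC(C)(C)[C@@H]2[C@@H](O)C1=O | intermediate
21 | dilithium 4,4,8,10β-tetramethyl-9-methylene-5α-H-octal-7-ene-6α,7-diolate | C=C1C(C)=C(O[Li])[C@H](O[Li])[C@H]2C(C)(C)CCC[C@]12C | intermediate
22 | 6α,8α-dihydroxy-4,4,8β,10β-tetramethyl-9-methylene-5α-decalin-7-one | C=C1[C@](C)(O)C(=O)[C@H](O)[C@H]2C(C)(C)CCC[C@]12C | intermediate
23 | angelic acid, (Z)-2-methylbut-2-enoic acid | C/C=C(/C)C(=O)O | starting material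
24 | (Z)-2-methylbut-2-enoic 2,4,6-trichlorobenzoic anhydride | C/C=C(/C)C(=O)OC(=O)c1c(Cl)cc(Cl)cc1Cl | intermediate
25 | 6α-angeloyloxy-8α-hydroxy-4,4,8β,10β-tetramethyl-9-methylene-5α-decalin-7-one | C=C1[C@](C)(O)C(=O)[C@H](OC(=O)/C(C)=C\C)[C@H]2C(C)(C)CCC[C@]12C | intermediate
26 | 6α-angeloyloxy-4,4,8β,10β-tetramethyl-9-methylene-5α-decalin-7β,8α-diol | C=C1[C@](C)(O)[C@@H](O)[C@H](OC(=O)/C(C)=C\C)[C@H]2C(C)(C)CCC[C@]12C | intermediate
27 | prop-2-yn-1-ol | C#CCO | starting material
28 | (E)-alkenylalane, dimethylaluminium (E)-3-(dimethylalumanyl)-2-methylprop-2-en-1-olate | C[Al](C)/C=C(\C)CO[Al](C)C | intermediate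
29 | (E)-3-iodo-2-methylprop-2-en-1-ol | I/C=C(\C)CO | intermediate
30 | (E)-3-iodo-2-methylprop-2-enal | I/C=C(\C)C=O | intermediate
31 | (E)-1-iodo-2-methylbuta-1,3-diene | I/C=C(\C)C=C | intermediate
32 | 9-[(6α-angeloyloxy-7β,8α-dihydroxy-4,4,8β,10β-tetramethyl-5α,9α-H-decalin-9β-yl)methyl]-9-borabicyclo[3.3.1]nonane | C(B1C2CCCC1CCC2)[C@H]1[C@](C)(O)[C@@H](O)[C@H](OC(=O)/C(C)=C\C)[C@H]2C(C)(C)CCC[C@@]21C | intermediate
33 | (12E)-6α-angeloyloxylabda-12,14-diene-7β,8α-diol, CNP0189082.1 | C=C/C(C)=C/C[C@H]1[C@](C)(O)[C@@H](O)[C@H](OC(=O)/C(C)=C\C)[C@H]2C(C)(C)CCC[C@@]21C | target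

**Step count**
- Total: 18 steps.
- Longest linear sequence: 12 steps (steps 3–11, 13, 14 and 18, from glutaric anhydride), which is two thirds of the total.

**Steps most likely to fail, with fallbacks**

Step 9 (the proposed new cycloisomerisation). The risk is that the cobalt hydride only isomerises the alkene or that hydrogen return to cobalt is slow. The fallback sets out from 15 and comes back at 16. Compound 15 is cyclised reductively under iron-hydride MHAT/Giese conditions (Fe(acac)3, PhSiH3, EtOH/ethylene glycol, 60 °C), a known alkene–enone coupling that for geometric reasons gives the cis-fused 4,4,8,9,10β-pentamethyl-5β-H-octal-8-en-7-one F1. A second IBX dehydrogenation (as in step 8) then re-forms C5=C6, erases the unwanted C5 centre and delivers 16.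

Step 11 (deconjugative α-hydroxylation of the dianion). The risks are α′- versus γ-deprotonation and α- versus γ-oxygenation. The fallback sets out from 20 and comes back at 22; it fixes the oxygen position by a sigmatropic shift instead of enolate oxidation.
- Soft enolisation with Et3SiOTf/Et3N gives the 6α,7-bis(triethylsilyloxy)-9-methylene-7-ene F2.
- Ionic γ-bromination with NBS (THF, 0 °C) gives the 11-bromo-6α-(triethylsilyloxy) enone F3.
- PhSeNa (from PhSeSePh and NaBH4, EtOH) gives the 11-(phenylselanyl) enone F4.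
- H2O2/pyridine oxidises selenium and the selenoxide undergoes [2,3]-sigmatropic rearrangement, which places oxygen on C8 from the open α face and moves the alkene to C9=C11; hydrolysis of the selenenate gives the 8α-hydroxy-6α-(triethylsilyloxy)-9-methylene ketone F5.
- Aqueous HF in MeCN removes the silyl group and gives 22.

Step 18 (hydroboration of a hindered methylene beside free hydroxyls, then Suzuki coupling). The risks are sluggish 9-BBN addition and slow transmetalation of the β-branched borane. The fallback sets out from 26 and comes back at 33.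
- BH3·SMe2 then NaBO3 gives, by the same α-face addition, the 9β-(hydroxymethyl) triol monoangelate F6.
- I2/PPh3/imidazole converts only the primary hydroxyl into the 9β-(iodomethyl) compound F7.
- Nickel-catalysed reductive cross-electrophile coupling of F7 with 31 (nickel diiodide, 4,4′-di-tert-butyl-2,2′-bipyridine, Zn, DMA, rt), which tolerates free hydroxyls, forms C11–C12 and gives 33.

**Further compounds**

F1 | step 9 | 4,4,8,9,10β-pentamethyl-5β-H-octal-8-en-7-one (cis-fused) | CC1=C(C)[C@@]2(C)CCCC(C)(C)[C@H]2CC1=O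
F2 | step 11 | 6α,7-bis(triethylsilyloxy)-4,4,8,10β-tetramethyl-9-methylene-5α-H-octal-7-ene | C=C1C(C)=C(O[Si](CC)(CC)CC)[C@H](O[Si](CC)(CC)CC)[C@H]2C(C)(C)CCC[C@]12C
F3 | step 11 | 11-bromo-6α-(triethylsilyloxy)-4,4,8,9,10β-pentamethyl-5α-H-octal-8-en-7-one | CC1=C(CBr)[C@@]2(C)CCCC(C)(C)[C@@H]2[C@@H](O[Si](CC)(CC)CC)C1=O
F4 | step 11 | 11-(phenylselanyl)-6α-(triethylsilyloxy)-4,4,8,9,10β-pentamethyl-5α-H-octal-8-en-7-one | CC1=C(C[Se]c3ccccc3)[C@@]2(C)CCCC(C)(C)[C@@H]2[C@@H](O[Si](CC)(CC)CC)C1=O
F5 | step 11 | 8α-hydroxy-6α-(triethylsilyloxy)-4,4,8β,10β-tetramethyl-9-methylene-5α-decalin-7-one | C=C1[C@](C)(O)C(=O)[C@H](O[Si](CC)(CC)CC)[C@H]2C(C)(C)CCC[C@]12C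
F6 | step 18 | 6α-angeloyloxy-9β-(hydroxymethyl)-4,4,8β,10β-tetramethyl-5α,9α-H-decalin-7β,8α-diol | OC[C@H]1[C@](C)(O)[C@@H](O)[C@H](OC(=O)/C(C)=C\C)[C@H]2C(C)(C)CCC[C@@]21C
F7 | step 18 | 6α-angeloyloxy-9β-(iodomethyl)-4,4,8β,10β-tetramethyl-5α,9α-H-decalin-7β,8α-diol | IC[C@H]1[C@](C)(O)[C@@H](O)[C@H](OC(=O)/C(C)=C\C)[C@H]2C(C)(C)CCC[C@@]21C
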